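**Plan**

1. Numbering as in eudesmanes: ring A = C1–C5 and C10, ring B = C5–C10; C14 is the methyl on C10, C15 the methyl on C4, C11–C13 the isopropylidene group on C7.
2. Cuts (backwards): the two ester C–O bonds; C7=C11 (aldol condensation with acetone); C4–O and C5–H (hydroboration of a 4-ene); C4=C5 (aldol closure of ring A); C6–C7 and C8–C9 (ring B); C1–C10 (Michael addition).
3. Enabling feature: C6 and C9 flank the C5–C10 bond in a 1,4-relationship. If C5 is a ketone, C6 is its only acidic methyl group and C9 can be a formyl group without α-hydrogen on the quaternary C10, so a two-carbon ketene equivalent (C7–C8) can be inserted by Michael addition followed by intramolecular Wittig olefination.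
4. Forward: the acyclic chain is joined by a Michael addition, ring B is closed first (step 6), ring A second by aldol condensation onto the same C5 carbonyl; then ring A is reduced and oxygenated, and ring B receives the isopropylidene group last.
5. Stereochemistry: C10 from a catalytic enantioselective Michael addition; C3 by hydride delivery to the α face; C4 and C5 together by syn hydroboration anti to C14 and to the C3 oxygen; the acyl centre comes with (R)-2-methylbutanoic acid.

Key step: step 6

Remark: the palladium complex of step 1 is taken to give the S adduct with (S)-BINAP; should the sense be the opposite, the (R)-BINAP complex is used.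
Remark: the target SMILES asks for the (R)-2-methylbutanoate; the acid 21 and compounds 1, 2, 7 and 8 are taken as purchasable.

**Route**

Step 1
Reactants: 1 tert-butyl 2-methyl-3-oxobutanoate; 2 pent-1-en-3-one
Product: 3 tert-butyl (2S)-2-acetyl-2-methyl-5-oxoheptanoate
Conditions: [Pd((S)-BINAP)(H2O)2](OTf)2 (5 mol %), THF, −20 °C
Reagents that add atoms: none
Why: Enantioselective Michael addition of the α-substituted β-keto ester to the vinyl ketone through a chiral palladium enolate; the BINAP ligand blocks one enolate face, so the new quaternary centre (later C10) should form with S configuration.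

Step 2
Reactants: 3 tert-butyl (2S)-2-acetyl-2-methyl-5-oxoheptanoate
Product: 4 tert-butyl (2S)-2-acetyl-4-(2-ethyl-1,3-dioxolan-2-yl)-2-methylbutanoate
Conditions: Me3SiOCH2CH2OSiMe3 (1.2 equiv), Me3SiOTf (2 mol %), CH2Cl2, −78 °C
Reagents that add atoms: 1,2-bis(trimethylsilyloxy)ethane, C[Si](C)(C)OCCO[Si](C)(C)C
Why: Silyl-triflate-catalysed ketalisation at low temperature should protect only the unhindered ethyl ketone (later C3), since the acetyl group sits on the quaternary carbon next to the bulky ester; no stereocentre is formed.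

Step 3
Reactants: 4 tert-butyl (2S)-2-acetyl-4-(2-ethyl-1,3-dioxolan-2-yl)-2-methylbutanoate
Product: 5 (2R)-2-[2-(2-ethyl-1,3-dioxolan-2-yl)ethyl]-2-methylbutane-1,3-diol (both epimers at the carbinol carbon)
Conditions: LiAlH4 (2 equiv), THF, 0 → 25 °C; aqueous NaOH work-up
Reagents that add atoms: none
Why: Hydride reduction of ketone and ester gives the 1,3-diol; the new carbinol centre is not controlled and disappears again in step 4, and the quaternary centre has no acidic hydrogen.

Step 4
Reactants: 5 (2R)-2-[2-(2-ethyl-1,3-dioxolan-2-yl)ethyl]-2-methylbutane-1,3-diol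
Product: 6 (2R)-2-acetyl-4-(2-ethyl-1,3-dioxolan-2-yl)-2-methylbutanal
Conditions: Dess–Martin periodinane (2.5 equiv), pyridine, CH2Cl2, 0 → 25 °C
Reagents that add atoms: none
Why: Dess–Martin oxidation of both hydroxyl groups under buffered, non-basic conditions gives the formyl group (later C9) and the acetyl group (later C5 and C6) without retro-Claisen cleavage of the β-keto aldehyde; no stereocentre is formed.

Step 5
Reactants: 7 (phenylthiomethyl)triphenylphosphonium chloride; 8 N,N-dimethylmethyleneiminium chloride (Eschenmoser's salt, chloride form)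
Product: 10 [1-(phenylthio)vinyl]triphenylphosphonium chloride, via Mannich adduct 9 (not isolated)
Conditions: Et3N (5 mol %), MeCN, 80 °C
Reagents that add atoms: none
Why: Mannich reaction of the methylene group that is acidified by phosphorus and sulfur with the iminium salt, followed by β-elimination of dimethylamine from adduct 9, gives the vinylphosphonium salt that serves as a ketene equivalent; no stereocentre is involved.

Step 6
Reactants: 6 (2R)-2-acetyl-4-(2-ethyl-1,3-dioxolan-2-yl)-2-methylbutanal; 10 [1-(phenylthio)vinyl]triphenylphosphonium chloride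
Product: 13 (2R)-2-[2-(2-ethyl-1,3-dioxolan-2-yl)ethyl]-2-methyl-4-(phenylthio)cyclohex-3-en-1-one, via sodium enolate 11 (not isolated), via phosphorus ylide 12 (not isolated)
Conditions: NaH (1.1 equiv), THF–DMF (4:1), 0 → 45 °C; 6 added over 2 h to NaH and 10 (1.3 equiv)
Reagents that add atoms: none
Why: NaH removes a proton from the acetyl methyl group C6, the only enolisable position of 6 (C10 is quaternary, the formyl group has no α-hydrogen, the C3 carbonyl is masked), and enolate 11 adds to the β-carbon of the vinylphosphonium salt (Michael addition, bond C6–C7) to give the sulfur-stabilised ylide 12 at C8. The ylide carbon then attacks the formyl carbon C9 in a 6-exo-trig closure and the oxaphosphetane loses Ph3P=O (intramolecular Wittig olefination, bond C8–C9 formed as C8=C9), so that ring B appears as a cyclohexenyl sulfide in which C8 is a masked ketone and C9 is already deoxygenated. The closest known reaction type is the Schweizer reaction of vinylphosphonium salts with nucleophiles that carry a carbonyl group, here in its 1-(phenylthio)vinyl, ketene-equivalent form. No stereocentre is created; the quaternary centre C10 set in step 1 has no acidic hydrogen and is carried through unchanged. The selectivity needed is chemoselectivity, that is C-alkylation of the enolate by 10 in preference to O-alkylation and to aldol addition to the formyl group of a second molecule. It is secured by the soft, cationic acceptor used in excess, by slow addition of 6 (low enolate concentration), by the reversibility of aldol addition to the hindered aldehyde and by the irreversible loss of Ph3P=O.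

Step 7
Reactants: 13 (2R)-2-[2-(2-ethyl-1,3-dioxolan-2-yl)ethyl]-2-methyl-4-(phenylthio)cyclohex-3-en-1-one
Product: 15 (4aR)-1,4a-dimethyl-6-(phenylthio)-4,4a,7,8-tetrahydronaphthalen-2(3H)-one, via diketone 14 (not isolated)
Conditions: 1 M HCl (0.1 equiv), THF–H2O, 40 °C; then KOH (0.5 equiv), MeOH, 50 °C
Reagents that add atoms: water, O
Why: Acid hydrolysis of the dioxolane and base-mediated intramolecular aldol condensation of C4 onto the C5 ketone (the ring-closing half of a Robinson annulation) give ring A as the tetrasubstituted enone, while the vinyl sulfide keeps C9 from acting as a nucleophile; no stereocentre is formed.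

Step 8
Reactants: 15 (4aR)-1,4a-dimethyl-6-(phenylthio)-4,4a,7,8-tetrahydronaphthalen-2(3H)-one
Product: 16 (4aR)-1,4a-dimethyl-4,4a,7,8-tetrahydronaphthalene-2,6(3H,5H)-dione
Conditions: HgCl2 (1.2 equiv), MeCN–H2O (3:1), 60 °C
Reagents that add atoms: water, O
Why: Mercury-assisted hydrolysis of the vinyl sulfide (protonation at C9, addition of water to the thionium ion at C8, loss of thiolate to HgCl2) frees the C8 ketone with C9 as a methylene group; no stereocentre is formed.

Step 9
Reactants: 16 (4aR)-1,4a-dimethyl-4,4a,7,8-tetrahydronaphthalene-2,6(3H,5H)-dione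
Product: 17 (8a'R)-5',8a'-dimethyl-3',4',8',8a'-tetrahydro-1'H-spiro[1,3-dioxolane-2,2'-naphthalen]-6'(7'H)-one (the C8 ethylene ketal of 16)
Conditions: HOCH2CH2OH (5 equiv), TsOH·H2O (5 mol %), 4 Å molecular sieves, CH2Cl2, 25 °C
Reagents that add atoms: ethylene glycol, OCCO
Why: Acid-catalysed ketalisation is chemoselective for the saturated C8 ketone, because the conjugated C3 ketone is much less electrophilic; no stereocentre is formed.

Step 10
Reactants: 17 (8a'R)-5',8a'-dimethyl-3',4',8',8a'-tetrahydro-1'H-spiro[1,3-dioxolane-2,2'-naphthalen]-6'(7'H)-one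
Product: 18 (6'S,8a'R)-5',8a'-dimethyl-3',4',6',7',8',8a'-hexahydro-1'H-spiro[1,3-dioxolane-2,2'-naphthalen]-6'-ol (3β allylic alcohol)
Conditions: NaBH4, CeCl3·7H2O, MeOH, −78 → 0 °C
Reagents that add atoms: none
Why: Luche 1,2-reduction of the enone; hydride should add to C3 from the α face, opposite to the angular methyl side of the half-chair, to give the equatorial 3β alcohol (3S).

Step 11
Reactants: 18 (6'S,8a'R)-5',8a'-dimethyl-3',4',6',7',8',8a'-hexahydro-1'H-spiro[1,3-dioxolane-2,2'-naphthalen]-6'-ol
Product: 20 (4a'R,5'S,6'S,8a'R)-5',8a'-dimethyloctahydro-1'H-spiro[1,3-dioxolane-2,2'-naphthalene]-5',6'-diol (3β,4α-diol, 4β-methyl, trans ring fusion), via organoborane 19 (not isolated)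
Conditions: BH3·THF (4 equiv), THF, 0 → 40 °C; then 3 M NaOH, 30 % H2O2, 0 → 40 °C
Reagents that add atoms: borane–tetrahydrofuran, [BH3-][O+]1CCCC1 (boron stays in 19 only); hydrogen peroxide, OO
Why: Hydroboration–oxidation of the tetrasubstituted double bond: boron should go to C4 (less hindered than C5, which lies next to the quaternary C10, and the carbon preferred next to an allylic oxygen) and hydrogen to C5, both from the α face opposite to C14 and to the C3 oxygen, and oxidation with retention then gives the 4α-hydroxy-4β-methyl centre (4S) and the trans ring fusion (5R).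

Step 12
Reactants: 20 (4a'R,5'S,6'S,8a'R)-5',8a'-dimethyloctahydro-1'H-spiro[1,3-dioxolane-2,2'-naphthalene]-5',6'-diol; 21 (2R)-2-methylbutanoic acid
Product: 22 (4a'R,5'S,6'S,8a'R)-5'-hydroxy-5',8a'-dimethyloctahydro-1'H-spiro[1,3-dioxolane-2,2'-naphthalen]-6'-yl (2R)-2-methylbutanoate
Conditions: DCC (1.3 equiv), DMAP (10 mol %), CH2Cl2, 0 → 25 °C
Reagents that add atoms: none
Why: Carbodiimide esterification with DMAP catalysis (Steglich esterification) acylates only the secondary C3 hydroxyl, the tertiary C4 hydroxyl being too hindered under these conditions, and the near-neutral activation should leave the α stereocentre of the acid intact.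

Step 13
Reactants: 22 (4a'R,5'S,6'S,8a'R)-5'-hydroxy-5',8a'-dimethyloctahydro-1'H-spiro[1,3-dioxolane-2,2'-naphthalen]-6'-yl (2R)-2-methylbutanoate
Product: 23 (4a'R,5'S,6'S,8a'R)-5'-acetoxy-5',8a'-dimethyloctahydro-1'H-spiro[1,3-dioxolane-2,2'-naphthalen]-6'-yl (2R)-2-methylbutanoate
Conditions: Ac2O (5 equiv), DMAP (1 equiv), Et3N, CH2Cl2, 40 °C
Reagents that add atoms: acetic anhydride, CC(=O)OC(C)=O
Why: DMAP-catalysed acetylation through the N-acetylpyridinium ion is the standard way to esterify a tertiary alcohol; no alkoxide is formed that could move the C3 ester, and no stereocentre is changed.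

Step 14
Reactants: 23 (4a'R,5'S,6'S,8a'R)-5'-acetoxy-5',8a'-dimethyloctahydro-1'H-spiro[1,3-dioxolane-2,2'-naphthalen]-6'-yl (2R)-2-methylbutanoate
Product: 24 (1S,2S,4aR,8aR)-1-acetoxy-1,4a-dimethyl-6-oxodecahydronaphthalen-2-yl (2R)-2-methylbutanoate
Conditions: 1 M HCl (0.2 equiv), THF–H2O, 40 °C
Reagents that add atoms: water, O
Why: Acid hydrolysis of the dioxolane frees the C8 ketone; secondary and tertiary esters are stable to dilute aqueous acid at this temperature, and no stereocentre is touched.

Step 15
Reactants: 24 (1S,2S,4aR,8aR)-1-acetoxy-1,4a-dimethyl-6-oxodecahydronaphthalen-2-yl (2R)-2-methylbutanoate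
Product: 26 (1S,2S,4aR,8aR)-1-acetoxy-7-(2-hydroxypropan-2-yl)-1,4a-dimethyl-6-oxodecahydronaphthalen-2-yl (2R)-2-methylbutanoate (C7 epimers), via lithium enolate 25 (not isolated)
Conditions: LiN(SiMe3)2 (1.05 equiv), THF, −78 °C; acetone (5 equiv), −78 °C; quench with H2O at −78 °C, pH 7 work-up
Reagents that add atoms: acetone, CC(C)=O
Why: Kinetic deprotonation with the hindered amide base takes place at C7 (C9 is a neopentyl methylene next to the quaternary C10, and the ester α-hydrogens are several pKa units less acidic), and aldol addition of the enolate to acetone follows; the new C7 centre is not controlled and is removed in step 16.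

Step 16
Reactants: 26 (1S,2S,4aR,8aR)-1-acetoxy-7-(2-hydroxypropan-2-yl)-1,4a-dimethyl-6-oxodecahydronaphthalen-2-yl (2R)-2-methylbutanoate
Product: 28 (1S,2S,4aR,8aR)-1-acetoxy-1,4a-dimethyl-6-oxo-7-(propan-2-ylidene)decahydronaphthalen-2-yl (2R)-2-methylbutanoate (the target), via mesylate 27 (not isolated)
Conditions: MsCl (1.5 equiv), Et3N (3 equiv), CH2Cl2, 0 °C; then DBU (2 equiv), 25 °C
Reagents that add atoms: methanesulfonyl chloride, CS(=O)(=O)Cl (its atoms stay in 27 and leave again)
Why: Mesylation of the tertiary aldol hydroxyl and base-induced E1cB elimination through the C7 enolate give the conjugated, tetrasubstituted isopropylidene ketone, the C7=C11 bond being the only position open to this mechanism; no stereocentre of the product is affected.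

**Compound list**

1 | tert-butyl 2-methyl-3-oxobutanoate | CC(=O)C(C)C(=O)OC(C)(C)C | starting material
2 | pent-1-en-3-one | CCC(=O)C=C | starting material
3 | tert-butyl (2S)-2-acetyl-2-methyl-5-oxoheptanoate | CCC(=O)CC[C@@](C)(C(C)=O)C(=O)OC(C)(C)C | intermediate
4 | tert-butyl (2S)-2-acetyl-4-(2-ethyl-1,3-dioxolan-2-yl)-2-methylbutanoate | CCC1(CC[C@@](C)(C(C)=O)C(=O)OC(C)(C)C)OCCO1 | intermediate
5 | (2R)-2-[2-(2-ethyl-1,3-dioxolan-2-yl)ethyl]-2-methylbutane-1,3-diol, both carbinol epimers | CCC1(CC[C@@](C)(C(C)O)CO)OCCO1 | intermediate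
6 | (2R)-2-acetyl-4-(2-ethyl-1,3-dioxolan-2-yl)-2-methylbutanal | CCC1(CC[C@@](C)(C(C)=O)C=O)OCCO1 | intermediate
7 | (phenylthiomethyl)triphenylphosphonium chloride | [Cl-].c1ccccc1SC[P+](c1ccccc1)(c1ccccc1)c1ccccc1 | starting material
8 | N,N-dimethylmethyleneiminium chloride | C=[N+](C)C.[Cl-] | starting material
9 | [2-(dimethylammonio)-1-(phenylthio)ethyl]triphenylphosphonium dichloride (Mannich adduct, racemic) | C[NH+](C)CC(Sc1ccccc1)[P+](c1ccccc1)(c1ccccc1)c1ccccc1.[Cl-].[Cl-] | intermediate (not isolated)
10 | [1-(phenylthio)vinyl]triphenylphosphonium chloride | C=C(Sc1ccccc1)[P+](c1ccccc1)(c1ccccc1)c1ccccc1.[Cl-] | intermediate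
11 | sodium enolate of 6 (enolate of the acetyl group, C5=C6) | CCC1(CC[C@@](C)(C(=C)[O-])C=O)OCCO1.[Na+] | intermediate (not isolated)
12 | phosphorus ylide Ph3P=C(SPh)CH2CH2C(=O)C(CH3)(CHO)CH2CH2(2-ethyl-1,3-dioxolan-2-yl), R at the quaternary carbon | CCC1(CC[C@@](C)(C(=O)CCC(Sc2ccccc2)=P(c2ccccc2)(c2ccccc2)c2ccccc2)C=O)OCCO1 | intermediate (not isolated)
13 | (2R)-2-[2-(2-ethyl-1,3-dioxolan-2-yl)ethyl]-2-methyl-4-(phenylthio)cyclohex-3-en-1-one | O=C1CCC(Sc2ccccc2)=C[C@@]1(C)CCC3(CC)OCCO3 | intermediate
14 | (2R)-2-methyl-2-(3-oxopentyl)-4-(phenylthio)cyclohex-3-en-1-one | O=C1CCC(Sc2ccccc2)=C[C@@]1(C)CCC(=O)CC | intermediate (not isolated)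
15 | (4aR)-1,4a-dimethyl-6-(phenylthio)-4,4a,7,8-tetrahydronaphthalen-2(3H)-one | CC1=C2CCC(Sc3ccccc3)=C[C@@]2(C)CCC1=O | intermediate
16 | (4aR)-1,4a-dimethyl-4,4a,7,8-tetrahydronaphthalene-2,6(3H,5H)-dione | CC1=C2CCC(=O)C[C@@]2(C)CCC1=O | intermediate
17 | (8a'R)-5',8a'-dimethyl-3',4',8',8a'-tetrahydro-1'H-spiro[1,3-dioxolane-2,2'-naphthalen]-6'(7'H)-one | CC1=C2CCC3(C[C@@]2(C)CCC1=O)OCCO3 | intermediate
18 | (6'S,8a'R)-5',8a'-dimethyl-3',4',6',7',8',8a'-hexahydro-1'H-spiro[1,3-dioxolane-2,2'-naphthalen]-6'-ol | CC1=C2CCC3(C[C@@]2(C)CC[C@@H]1O)OCCO3 | intermediate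
19 | organoborane (C4 boryl, C3 O-boryl; simplest member of the borane mixture) | BO[C@H]1CC[C@]2(C)CC3(CC[C@H]2[C@]1(C)B)OCCO3 | intermediate (not isolated)
20 | (4a'R,5'S,6'S,8a'R)-5',8a'-dimethyloctahydro-1'H-spiro[1,3-dioxolane-2,2'-naphthalene]-5',6'-diol | O[C@H]1CC[C@]2(C)CC3(CC[C@H]2[C@]1(C)O)OCCO3 | intermediate
21 | (2R)-2-methylbutanoic acid | CC[C@@H](C)C(=O)O | starting material
22 | (4a'R,5'S,6'S,8a'R)-5'-hydroxy-5',8a'-dimethyloctahydro-1'H-spiro[1,3-dioxolane-2,2'-naphthalen]-6'-yl (2R)-2-methylbutanoate | CC[C@@H](C)C(=O)O[C@H]1CC[C@]2(C)CC3(CC[C@H]2[C@]1(C)O)OCCO3 | intermediate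
23 | (4a'R,5'S,6'S,8a'R)-5'-acetoxy-5',8a'-dimethyloctahydro-1'H-spiro[1,3-dioxolane-2,2'-naphthalen]-6'-yl (2R)-2-methylbutanoate | CC[C@@H](C)C(=O)O[C@H]1CC[C@]2(C)CC3(CC[C@H]2[C@]1(C)OC(C)=O)OCCO3 | intermediate
24 | (1S,2S,4aR,8aR)-1-acetoxy-1,4a-dimethyl-6-oxodecahydronaphthalen-2-yl (2R)-2-methylbutanoate | CC[C@@H](C)C(=O)O[C@H]1CC[C@]2(C)CC(=O)CC[C@H]2[C@]1(C)OC(C)=O | intermediate
25 | lithium enolate of 24 (C7=C8 enolate) | CC[C@@H](C)C(=O)O[C@H]1CC[C@]2(C)CC([O-])=CC[C@H]2[C@]1(C)OC(C)=O.[Li+] | intermediate (not isolated)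
26 | (1S,2S,4aR,8aR)-1-acetoxy-7-(2-hydroxypropan-2-yl)-1,4a-dimethyl-6-oxodecahydronaphthalen-2-yl (2R)-2-methylbutanoate, C7 epimers | CC[C@@H](C)C(=O)O[C@H]1CC[C@]2(C)CC(=O)C(C(C)(C)O)C[C@H]2[C@]1(C)OC(C)=O | intermediate
27 | methanesulfonate of 26 at the tertiary hydroxyl | CC[C@@H](C)C(=O)O[C@H]1CC[C@]2(C)CC(=O)C(C(C)(C)OS(C)(=O)=O)C[C@H]2[C@]1(C)OC(C)=O | intermediate (not isolated)
28 | (1S,2S,4aR,8aR)-1-acetoxy-1,4a-dimethyl-6-oxo-7-(propan-2-ylidene)decahydronaphthalen-2-yl (2R)-2-methylbutanoate | CC[C@@H](C)C(=O)O[C@H]1CC[C@]2(C)CC(=O)C(=C(C)C)C[C@H]2[C@]1(C)OC(C)=O | target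

**Count and risks**

Total step count: 16. Longest linear sequence: 15 steps (steps 1–4 and 6–16); step 5 is a one-step side branch.

Step 6. The sodium enolate of 6 may add to the formyl group of a second molecule, or the β-keto aldehyde may lose its formyl group, faster than the enolate is trapped by 10. The fallback sets out from 2 and comes back to the route at 17; ring B is then bought and ring A is built onto it by a Robinson annulation. Racemic 7-methyl-1,4-dioxaspiro[4.5]decan-8-one F1 is condensed with (R)-1-phenylethylamine (toluene, reflux, removal of water) to the imine (1R)-N-(7-methyl-1,4-dioxaspiro[4.5]decan-8-ylidene)-1-phenylethanamine F2. Its secondary enamine tautomer should add to 2 (THF, 25 °C) on the face away from the phenyl group to give the imine of the Michael adduct F3. Aqueous acetic acid frees (7R)-7-methyl-7-(3-oxopentyl)-1,4-dioxaspiro[4.5]decan-8-one F4 and the amine, and NaOMe in MeOH closes ring A by aldol condensation to 17.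

Step 11. Hydroboration of the hindered tetrasubstituted double bond may be slow or unselective (boron at C5 instead of C4, or attack from the β face). The fallback sets out from 17 and comes back at 20; it replaces steps 10 and 11 by reductive enolate chemistry. Li in NH3–THF (−78 °C) reduces the enone and, by axial protonation at C5, should give the trans-fused lithium enolate F5, which is trapped with Me3SiCl and Et3N as the silyl enol ether F6. Epoxidation with mCPBA (NaHCO3, CH2Cl2, 0 °C) from the α face and silyl migration (Rubottom oxidation) give the α-silyloxy ketone F7, and dilute HCl in THF gives the 4α-hydroxy-4β-methyl-3-ketone F8. NaBH4 (MeOH, −20 °C), with hydride entering C3 axially from the α face, then gives 20.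

Step 15. The strong base may also deprotonate the ester groups or cause acyl transfer, and the lithium aldolate may revert by retro-aldol cleavage on work-up. The fallback sets out from 24 and comes back at 26; it avoids strong base. The ketone is enolised toward C7 with Me3SiOTf and Et3N (CH2Cl2, 0 °C) to the silyl enol ether F9, which adds to acetone under TiCl4 (CH2Cl2, −78 °C; Mukaiyama aldol addition) to give 26.

**Further compounds**

F1 | step 6 | 7-methyl-1,4-dioxaspiro[4.5]decan-8-one (racemic) | CC1CC2(CCC1=O)OCCO2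
F2 | step 6 | (1R)-N-(7-methyl-1,4-dioxaspiro[4.5]decan-8-ylidene)-1-phenylethanamine | CC1CC2(CCC1=N[C@H](C)c1ccccc1)OCCO2
F3 | step 6 | (1R)-N-[(7R)-7-methyl-7-(3-oxopentyl)-1,4-dioxaspiro[4.5]decan-8-ylidene]-1-phenylethanamine | CCC(=O)CC[C@]1(C)CC2(CCC1=N[C@H](C)c1ccccc1)OCCO2
F4 | step 6 | (7R)-7-methyl-7-(3-oxopentyl)-1,4-dioxaspiro[4.5]decan-8-one | CCC(=O)CC[C@]1(C)CC2(CCC1=O)OCCO2
F5 | step 11 | trans-fused lithium enolate (C3=C4) from 17 | CC1=C([O-])CC[C@]2(C)CC3(CC[C@@H]12)OCCO3.[Li+]
F6 | step 11 | trimethylsilyl enol ether (C3=C4) of the trans-fused ketone, C8 dioxolane | CC1=C(O[Si](C)(C)C)CC[C@]2(C)CC3(CC[C@@H]12)OCCO3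
F7 | step 11 | 4α-trimethylsilyloxy-4β-methyl-3-ketone, trans-fused, C8 dioxolane | O=C1CC[C@]2(C)CC3(CC[C@H]2[C@]1(C)O[Si](C)(C)C)OCCO3
F8 | step 11 | 4α-hydroxy-4β-methyl-3-ketone, trans-fused, C8 dioxolane | O=C1CC[C@]2(C)CC3(CC[C@H]2[C@]1(C)O)OCCO3
F9 | step 15 | trimethylsilyl enol ether (C7=C8) of 24 | CC[C@@H](C)C(=O)O[C@H]1CC[C@]2(C)CC(O[Si](C)(C)C)=CC[C@H]2[C@]1(C)OC(C)=O
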